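**Plan**

1. Retrosynthesis: the two O-benzyl groups on ring B and the 3-O-methyl group come off first, then the C3–O bond (enol ether oxidation), which leads back to (2S)-flavanone 11.
2. The C2–C3 bond of ring C is cut next: C2 is benzylic, carries O1 and ring B, and lies six atoms from C3 along C3–C4–C4a–C8a–O1–C2, so a carbenoid at C3 beside the C4 ketone on ring A can insert into a C2–H bond of an aryl benzyl ether.
3. Diazoketone 10 goes back to methyl ketone 8, and the O1–CH2 bond of 8 to hydroxyacetophenone 2 (ring A) and benzylic alcohol 7 (ring B).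
4. Forward: rings A and B are prepared separately and joined at O1, ring C is closed by the C–H insertion, then C3 is hydroxylated and methylated and the two phenols are set free.
5. Stereochemistry: C2 is set by the chiral dirhodium catalyst (choice between two enantiotopic hydrogens); C3 follows from C2, the oxidant adding anti to the aryl group to give the 2,3-trans (2R,3R) arrangement.

Key step: step 7

Catalyst: the Rh2(PTTL)4 enantiomer that delivers the 2S ring is chosen by trial; either can be made from the corresponding tert-leucine.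
Remark: flavan numbering (O1, C2, C3, C4, C4a, C5–C8, C8a) is used for ring positions throughout.

**Route**

Step 1
Reactants: 1 3,4,5-trimethoxyphenol
Product: 2 1-(2-hydroxy-4,5,6-trimethoxyphenyl)ethan-1-one
Conditions: AcOH, BF3·OEt2, 90 °C; then ice-water
Reagents that add atoms: acetic acid, CC(=O)O
Why: Friedel–Crafts C-acylation of a highly activated phenol goes ortho to the hydroxyl group, and because the two ortho positions of 1 are equivalent only one ketone can form.

Step 2
Reactants: 3 2-methoxybenzene-1,4-diol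
Product: 4 1,4-bis(benzyloxy)-2-methoxybenzene
Conditions: BnBr, K2CO3, DMF, 50 °C, under N2
Reagents that add atoms: benzyl bromide, BrCc1ccccc1
Why: Double Williamson etherification of the hydroquinone with an SN2-reactive benzyl halide, run under nitrogen so that the phenoxide is not oxidised to the quinone.

Step 3
Reactants: 4 1,4-bis(benzyloxy)-2-methoxybenzene
Product: 6 2,5-bis(benzyloxy)-4-methoxybenzaldehyde, via iminium chloride 5 (not isolated)
Conditions: POCl3, DMF, 0 → 70 °C; then ice-water
Reagents that add atoms: N,N-dimethylformamide, CN(C)C=O; water, O; phosphoryl chloride, O=P(Cl)(Cl)Cl (chloride counter-ion of 5 only)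
Why: Vilsmeier–Haack formylation takes place at the one unhindered position activated by two donors (para to OMe, ortho to OBn), as 1,2,4-trimethoxybenzene gives 2,4,5-trimethoxybenzaldehyde, and water then hydrolyses the iminium salt to the aldehyde.

Step 4
Reactants: 6 2,5-bis(benzyloxy)-4-methoxybenzaldehyde
Product: 7 [2,5-bis(benzyloxy)-4-methoxyphenyl]methanol
Conditions: NaBH4, MeOH/THF, 0 °C
Reagents that add atoms: none
Why: Borohydride reduction of an aryl aldehyde to the benzylic alcohol, which touches neither the aryl ethers nor the benzyl groups.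

Step 5
Reactants: 2 1-(2-hydroxy-4,5,6-trimethoxyphenyl)ethan-1-one; 7 [2,5-bis(benzyloxy)-4-methoxyphenyl]methanol
Product: 8 1-{2-[(2,5-bis(benzyloxy)-4-methoxyphenyl)methoxy]-4,5,6-trimethoxyphenyl}ethan-1-one
Conditions: PPh3, DIAD, THF, 0 °C → rt
Reagents that add atoms: none
Why: Mitsunobu etherification, in which the hydrogen-bonded phenol of 2 (pKa near 10) protonates the betaine and its phenoxide displaces the primary benzylic oxyphosphonium group by SN2, so that no unstable electron-rich benzyl halide has to be handled.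

Step 6
Reactants: 8 1-{2-[(2,5-bis(benzyloxy)-4-methoxyphenyl)methoxy]-4,5,6-trimethoxyphenyl}ethan-1-one
Product: 10 1-{2-[(2,5-bis(benzyloxy)-4-methoxyphenyl)methoxy]-4,5,6-trimethoxyphenyl}-2-diazoethan-1-one, via trifluoroacetyl ketone 9 (not isolated)
Conditions: LiN(SiMe3)2, THF, −78 °C; CF3CO2CH2CF3, −78 °C; AcOH quench, aqueous work-up; crude 9, MsN3, Et3N, H2O, MeCN, rt
Reagents that add atoms: methanesulfonyl azide, CS(=O)(=O)N=[N+]=[N-]; 2,2,2-trifluoroethyl trifluoroacetate, O=C(OCC(F)(F)F)C(F)(F)F (its trifluoroacetyl group is carried by 9 only and is lost again)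
Why: Detrifluoroacetylative Regitz-type diazo transfer, in which Claisen trifluoroacetylation of the kinetic lithium enolate turns the methyl group into a 1,3-diketone whose enolate adds to the sulfonyl azide and fragments to the diazomethyl ketone, all without the strong acid that the electron-rich benzyl aryl ether would not survive.

Step 7
Reactants: 10 1-{2-[(2,5-bis(benzyloxy)-4-methoxyphenyl)methoxy]-4,5,6-trimethoxyphenyl}-2-diazoethan-1-one
Product: 11 (2S)-2-[2,5-bis(benzyloxy)-4-methoxyphenyl]-5,6,7-trimethoxy-2,3-dihydro-4H-chromen-4-one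
Conditions: Rh2(PTTL)4 (dirhodium tetrakis[N-phthaloyl-tert-leucinate], 2 mol %, enantiomer giving the 2S flavanone), CH2Cl2, 4 Å MS, 0 °C, slow addition of 10
Reagents that add atoms: none
Why: The dirhodium catalyst expels N2 from 10 to give an electrophilic divalent-rhodium carbenoid at C3, which inserts through a concerted three-centre, hydride-transfer-like transition state into one C–H bond of the O1–CH2–aryl group; this is the known intramolecular carbenoid C–H insertion of ortho-alkoxyaryl diazoketones to chroman-4-ones. Ring C closes by 1,6-insertion (carbenoid carbon, C4, C4a, C8a, O1, C2), the only ring size open to C–H insertion because the fifth atom of the chain is the ether oxygen. The new stereocentre C2 is controlled by the catalyst alone: the substrate is achiral and the N-phthaloyl-tert-leucinate ligands let only one of the two enantiotopic hydrogens reach the carbenoid. The step needs chemoselectivity for insertion over capture of the carbenoid by O1 (oxonium ylide, then Stevens [1,2]-benzyl shift), site selectivity over the primary C–H bonds of the C5 methoxy group and the remote benzyl ether methylenes, and suppression of carbene dimerisation. The substrate supports this because the reacting C–H bond is doubly activated (α to O1 and benzylic to a ring with ortho and para alkoxy donors) while the lone pairs of O1 are delocalised into the acylated ring A, and the bulky ligands together with slow addition at high dilution disfavour ylide formation and dimerisation. Crystallisation of 11 should allow the enantiomeric purity to be raised if needed.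

Step 8
Reactants: 11 (2S)-2-[2,5-bis(benzyloxy)-4-methoxyphenyl]-5,6,7-trimethoxy-2,3-dihydro-4H-chromen-4-one
Product: 12 {[(2S)-2-[2,5-bis(benzyloxy)-4-methoxyphenyl]-5,6,7-trimethoxy-2H-chromen-4-yl]oxy}trimethylsilane
Conditions: LiN(i-Pr)2, Me3SiCl (present from the start), THF, −78 °C; Et3N, pentane, filtration; crude product used at once
Reagents that add atoms: chlorotrimethylsilane, C[Si](C)(C)Cl
Why: Kinetic enolisation with in situ silylation (silyl enol ether formation) traps the C3 enolate before it can expel the O1 phenoxide by E1cB opening of ring C, so C2 is left untouched.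

Step 9
Reactants: 12 {[(2S)-2-[2,5-bis(benzyloxy)-4-methoxyphenyl]-5,6,7-trimethoxy-2H-chromen-4-yl]oxy}trimethylsilane
Product: 14 (2R,3R)-2-[2,5-bis(benzyloxy)-4-methoxyphenyl]-3-hydroxy-5,6,7-trimethoxy-2,3-dihydro-4H-chromen-4-one, via silyloxy epoxide 13 (not isolated)
Conditions: dimethyldioxirane, acetone/CH2Cl2, −40 → 0 °C; then aq. citric acid, THF, 0 °C
Reagents that add atoms: dimethyldioxirane, CC1(C)OO1
Why: Rubottom oxidation, in which the dioxirane epoxidises the enol ether from the face opposite the C2 aryl group and mild acid opens the silyloxy oxirane to the α-hydroxy ketone, so C3 is set trans to the aryl group by substrate control (the C2 descriptor changes from S to R only because C3 now outranks the aryl carbon).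

Step 10
Reactants: 14 (2R,3R)-2-[2,5-bis(benzyloxy)-4-methoxyphenyl]-3-hydroxy-5,6,7-trimethoxy-2,3-dihydro-4H-chromen-4-one
Product: 15 (2R,3R)-2-[2,5-bis(benzyloxy)-4-methoxyphenyl]-3,5,6,7-tetramethoxy-2,3-dihydro-4H-chromen-4-one
Conditions: Me3OBF4, 1,8-bis(dimethylamino)naphthalene, 4 Å MS, CH2Cl2, 0 °C → rt
Reagents that add atoms: trimethyloxonium tetrafluoroborate, C[O+](C)C.F[B-](F)(F)F
Why: O-alkylation of the secondary alcohol by a trialkyloxonium salt with a hindered, non-nucleophilic amine as proton acceptor avoids the alkoxide conditions that would open ring C by retro-oxa-Michael reaction or epimerise C3.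

Step 11
Reactants: 15 (2R,3R)-2-[2,5-bis(benzyloxy)-4-methoxyphenyl]-3,5,6,7-tetramethoxy-2,3-dihydro-4H-chromen-4-one
Product: 16 (2R,3R)-2-(2,5-dihydroxy-4-methoxyphenyl)-3,5,6,7-tetramethoxy-2,3-dihydro-4H-chromen-4-one
Conditions: H2 (1 atm), 10% Pd/C, degassed EtOAc, rt; filtration under argon
Reagents that add atoms: none
Why: Catalytic hydrogenolysis of the two benzyl aryl ethers over palladium is much faster than cleavage of the cyclic C2–O1 ether or reduction of the aryl ketone, and the neutral conditions leave both stereocentres and the air-sensitive hydroquinone intact.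

**Compound list**

1 | 3,4,5-trimethoxyphenol | COc1cc(O)cc(OC)c1OC | starting material
2 | 1-(2-hydroxy-4,5,6-trimethoxyphenyl)ethan-1-one | CC(=O)c1c(O)cc(OC)c(OC)c1OC | intermediate
3 | 2-methoxybenzene-1,4-diol (2-methoxyhydroquinone) | COc1cc(O)ccc1O | starting material
4 | 1,4-bis(benzyloxy)-2-methoxybenzene | COc1cc(OCc2ccccc2)ccc1OCc1ccccc1 | intermediate
5 | N-{[2,5-bis(benzyloxy)-4-methoxyphenyl]methylidene}-N-methylmethanaminium chloride (formed in the flask in step 3) | C[N+](C)=Cc1cc(OCc2ccccc2)c(OC)cc1OCc1ccccc1.[Cl-] | intermediate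
6 | 2,5-bis(benzyloxy)-4-methoxybenzaldehyde | COc1cc(OCc2ccccc2)c(C=O)cc1OCc1ccccc1 | intermediate
7 | [2,5-bis(benzyloxy)-4-methoxyphenyl]methanol | COc1cc(OCc2ccccc2)c(CO)cc1OCc1ccccc1 | intermediate
8 | 1-{2-[(2,5-bis(benzyloxy)-4-methoxyphenyl)methoxy]-4,5,6-trimethoxyphenyl}ethan-1-one | COc1cc(OCc2ccccc2)c(COc2cc(OC)c(OC)c(OC)c2C(C)=O)cc1OCc1ccccc1 | intermediate
9 | 1-{2-[(2,5-bis(benzyloxy)-4-methoxyphenyl)methoxy]-4,5,6-trimethoxyphenyl}-4,4,4-trifluorobutane-1,3-dione (formed in the flask in step 6) | COc1cc(OCc2ccccc2)c(COc2cc(OC)c(OC)c(OC)c2C(=O)CC(=O)C(F)(F)F)cc1OCc1ccccc1 | intermediate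
10 | 1-{2-[(2,5-bis(benzyloxy)-4-methoxyphenyl)methoxy]-4,5,6-trimethoxyphenyl}-2-diazoethan-1-one | COc1cc(OCc2ccccc2)c(COc2cc(OC)c(OC)c(OC)c2C(=O)C=[N+]=[N-])cc1OCc1ccccc1 | intermediate
11 | (2S)-2-[2,5-bis(benzyloxy)-4-methoxyphenyl]-5,6,7-trimethoxy-2,3-dihydro-4H-chromen-4-one | COc1cc(OCc2ccccc2)c([C@H]2Oc3cc(OC)c(OC)c(OC)c3C(=O)C2)cc1OCc1ccccc1 | intermediate
12 | {[(2S)-2-[2,5-bis(benzyloxy)-4-methoxyphenyl]-5,6,7-trimethoxy-2H-chromen-4-yl]oxy}trimethylsilane | COc1cc(OCc2ccccc2)c([C@H]2Oc3cc(OC)c(OC)c(OC)c3C(O[Si](C)(C)C)=C2)cc1OCc1ccccc1 | intermediate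
13 | {[(1aR,2R,7bR)-2-[2,5-bis(benzyloxy)-4-methoxyphenyl]-5,6,7-trimethoxy-1a,2-dihydro-7bH-oxireno[2,3-c]chromen-7b-yl]oxy}trimethylsilane, the 3,4-epoxide of 12 with the oxirane anti to the aryl group (formed in the flask in step 9) | COc1cc(OCc2ccccc2)c([C@H]2Oc3cc(OC)c(OC)c(OC)c3[C@]4(O[Si](C)(C)C)O[C@H]24)cc1OCc1ccccc1 | intermediate
14 | (2R,3R)-2-[2,5-bis(benzyloxy)-4-methoxyphenyl]-3-hydroxy-5,6,7-trimethoxy-2,3-dihydro-4H-chromen-4-one | COc1cc(OCc2ccccc2)c([C@H]2Oc3cc(OC)c(OC)c(OC)c3C(=O)[C@@H]2O)cc1OCc1ccccc1 | intermediate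
15 | (2R,3R)-2-[2,5-bis(benzyloxy)-4-methoxyphenyl]-3,5,6,7-tetramethoxy-2,3-dihydro-4H-chromen-4-one | COc1cc(OCc2ccccc2)c([C@H]2Oc3cc(OC)c(OC)c(OC)c3C(=O)[C@@H]2OC)cc1OCc1ccccc1 | intermediate
16 | (2R,3R)-2-(2,5-dihydroxy-4-methoxyphenyl)-3,5,6,7-tetramethoxy-2,3-dihydro-4H-chromen-4-one (CNP0150769.1) | COc1cc(O)c([C@H]2Oc3cc(OC)c(OC)c(OC)c3C(=O)[C@@H]2OC)cc1O | target

**Count**

Total steps: 11. Longest linear sequence: 10 steps (3 → 16 through steps 2–11); the ring A branch (step 1) joins at step 5.

**Steps most likely to fail**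

1. Step 7. The carbenoid may be captured by a lone pair of O1 (oxonium ylide formation followed by [1,2]-benzyl migration) instead of inserting into the C–H bond, or the catalyst may discriminate poorly between the two enantiotopic hydrogens. The fallback forms the C2–aryl bond instead of the C2–C3 bond; it sets out from 2 and 4 and comes back at 11. Ketone 2 is condensed with DMF dimethyl acetal to the enaminone (E)-3-(dimethylamino)-1-(2-hydroxy-4,5,6-trimethoxyphenyl)prop-2-en-1-one F1, which closes with HCl in CH2Cl2 to 5,6,7-trimethoxy-4H-chromen-4-one F2. Ether 4 is brominated para to the methoxy group with NBS in MeCN to 1,4-bis(benzyloxy)-2-bromo-5-methoxybenzene F3, and bromine–lithium exchange with n-BuLi, B(Oi-Pr)3 and aqueous work-up should give [2,5-bis(benzyloxy)-4-methoxyphenyl]boronic acid F4. Asymmetric Hayashi–Miyaura 1,4-addition of F4 to F2 with a monovalent rhodium catalyst ([RhCl(C2H4)2]2, a chiral diene ligand of the antipode that gives 2S, aqueous KOH, toluene) should then deliver 11.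

2. Step 8. Enolisation may be followed by β-elimination of the O1 phenoxide (E1cB opening of ring C to the chalcone), which erases C2, or the silyl enol ether may hydrolyse before oxidation. The fallback builds the 2,3-trans hydroxy ketone from an epoxide and never enolises a closed ring C; it sets out from 2 and 6 and comes back at 14. Phenol 2 is protected with MOMCl and i-Pr2NEt as 1-[2-(methoxymethoxy)-4,5,6-trimethoxyphenyl]ethan-1-one F5. Claisen–Schmidt condensation of F5 with aldehyde 6 (KOH, EtOH) gives (E)-3-[2,5-bis(benzyloxy)-4-methoxyphenyl]-1-[2-(methoxymethoxy)-4,5,6-trimethoxyphenyl]prop-2-en-1-one F6. Juliá–Colonna epoxidation (poly-L-leucine, urea–H2O2, DBU, THF) should give {(2R,3S)-3-[2,5-bis(benzyloxy)-4-methoxyphenyl]oxiran-2-yl}[2-(methoxymethoxy)-4,5,6-trimethoxyphenyl]methanone F7. Methanolic HCl then removes the acetal, and the freed phenol opens the oxirane at the benzylic carbon with inversion (6-endo) to 14, both stereocentres coming from the epoxide.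

3. Step 5. The activated benzyloxyphosphonium ion may ionise and C-benzylate the electron-rich phenol, or the hydrogen-bonded phenol may react too slowly. The fallback replaces the redox condensation by a Williamson alkylation; it sets out from 7 and comes back at 8. Alcohol 7 is converted with MsCl, LiCl and 2,4,6-collidine in DMF at 0 °C into 1,4-bis(benzyloxy)-2-(chloromethyl)-5-methoxybenzene F8, which is used at once with 2 and K2CO3 in DMF, where the potassium phenoxide should alkylate on oxygen to give 8.

**Further compounds**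

F1 | step 7 | (E)-3-(dimethylamino)-1-(2-hydroxy-4,5,6-trimethoxyphenyl)prop-2-en-1-one | CN(C)/C=C/C(=O)c1c(O)cc(OC)c(OC)c1OC
F2 | step 7 | 5,6,7-trimethoxy-4H-chromen-4-one | COc1cc2occc(=O)c2c(OC)c1OC
F3 | step 7 | 1,4-bis(benzyloxy)-2-bromo-5-methoxybenzene | COc1cc(OCc2ccccc2)c(Br)cc1OCc1ccccc1
F4 | step 7 | [2,5-bis(benzyloxy)-4-methoxyphenyl]boronic acid | COc1cc(OCc2ccccc2)c(B(O)O)cc1OCc1ccccc1
F5 | step 8 | 1-[2-(methoxymethoxy)-4,5,6-trimethoxyphenyl]ethan-1-one | CC(=O)c1c(OCOC)cc(OC)c(OC)c1OC
F6 | step 8 | (E)-3-[2,5-bis(benzyloxy)-4-methoxyphenyl]-1-[2-(methoxymethoxy)-4,5,6-trimethoxyphenyl]prop-2-en-1-one | COCOc1cc(OC)c(OC)c(OC)c1C(=O)/C=C/c1cc(OCc2ccccc2)c(OC)cc1OCc1ccccc1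
F7 | step 8 | {(2R,3S)-3-[2,5-bis(benzyloxy)-4-methoxyphenyl]oxiran-2-yl}[2-(methoxymethoxy)-4,5,6-trimethoxyphenyl]methanone | COCOc1cc(OC)c(OC)c(OC)c1C(=O)[C@@H]1O[C@H]1c1cc(OCc2ccccc2)c(OC)cc1OCc1ccccc1
F8 | step 5 | 1,4-bis(benzyloxy)-2-(chloromethyl)-5-methoxybenzene | COc1cc(OCc2ccccc2)c(CCl)cc1OCc1ccccc1
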